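In a one-step world the decay of the starting material would give the end state, but in this flask the material leaves by several outlets, so I need its end point and then the ratio in which the outlets share it.

the same everywhere: starting material 0.20 M

|  | first nucleophile | second nucleophile | remark | time |
|---|---|---|---|---|
| larch | 0.30 M | 0.40 M (fed, over 10 h) | the very flask that is asked about, followed so far |  |
| flask | 0.300 M | 0.400 M (fed, over 10 h) |  | 5.0 d |

larch run (percent of the starting material charged)

| time / h | starting material / % | target / % | other capture product / % |
|---|---|---|---|
| 2.00 | 79.0 | 5.1 | 6.4 |
| 4.00 | 63.6 | 8.0 | 16.5 |
| 6.00 | 50.6 | 9.1 | 26.4 |
| 12.0 | 25.6 | 11.3 | 46.9 |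
| 25.0 | 5.7 | 12.8 | 62.6 |

(standard deviation of a reading: 0.3 percentage points)

- the reaction counts as stopped when no species that holds the starting material changes by six tenths of a point or more over the second half of the time

- which holds at 5.0 d: what has brought the reaction to rest, or that it has not come to rest (all of the starting material has reacted / the first nucleophile has run out first / forward and back rates have come level / the second nucleophile has run out first / it is still moving)
- conversion of starting material at 5.0 d
- amount of target at 5.0 d, in percent of the starting material charged
- amount of other capture product at 5.0 d, in percent of the starting material charged
- amount of target if the flask were left three thousand times as long, in percent of the starting material charged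

1. The larch readings of starting material, from 2.00 h to 25.0 h, give a first-order constant 0.114 h⁻¹, so by 5.0 d I expect <0.001 % of it. Its charge is smaller than that of either nucleophile, which makes it the limiting reagent, so I expect the flask to rest with the starting material consumed.

2. Between 12.0 h and 25.0 h, after the feed, other capture product takes a share 0.789 of the starting material lost, so the remainder carries it to 67.1 %.

3. Let M be the missing part, what the charge lacks after the 3 readings are subtracted. At 25.0 h, M is 18.9 %, and target over M is 0.677. At 6.00 h that ratio reads 0.655, although the gain of other capture product per gain of target climbs from 3.48 to 10.5.

4. What escapes capture therefore splits as target and M, which gives target 13.3 %.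

5. The weak link is that single ratio: M carries a scatter of 0.52 percentage points. At 12.0 h, M is 16.2 %, so pooling the last two readings gives the branching ratio, target per unit of missing material, r = 0.687, and I commit to target 13.4 %, also for the long wait.

The forecast gives all of the starting material has reacted, conversion 100 %, target 13.4 % and other capture product 67 %, saying “Neither nucleophile runs out, and no late leak shows, so the flask should rest because the starting material is consumed.” For the long wait it gives 15.5 %, which differs from my figure.

The flask gives all of the starting material has reacted, conversion >99.9 %, target 13.4 %, other capture product 67.4 %, and after the long wait target 13.4 %.

    starting material → intermediate (k = 0.114 h⁻¹)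
    second nucleophile + intermediate → other capture product (k = 34.2 L mol⁻¹ h⁻¹)
    starting material + intermediate → side product (k = 0.120 L mol⁻¹ h⁻¹)
    first nucleophile + intermediate → target (k = 3.21 L mol⁻¹ h⁻¹)
    intermediate → solvolysis product (k = 1.29 h⁻¹)

In the flask, at 0.253 d, while starting material still feeds the intermediate, capture by second nucleophile uses the intermediate 5.0 times as fast as solvolysis does. By 2.50 d starting material in the flask stands at 0.107 %, and target reads 13.4 % at 50.0 d. Solvolysis product in the flask stands at 18.8 % at 5.00 d, and r, 0.687, times that is 12.9 %, beside target 13.4 %. In the neighbour flask with 0.10 M of second nucleophile, other capture product reaches 33.3 %, the split of the rest by r gives 27.2 %, and target stands at 26.7 %.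

All runs stem from a simulated flask on assumed constants, noise included.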